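Start from a constant the runs offer: the feed, the rate at which Z appears while D is plentiful.

all flasks: J 110 mM (held)
- winter: D 0.14 M; run made earlier
- noon: D 0.58 M; run made earlier
- flask: D 0.29 M; time 2.0 min

| run | time / min | Z / % | D / % |
|---|---|---|---|
| winter | 0.167 | 15.1 | 85.3 |
| winter | 0.333 | 32.1 | 68.6 |
| winter | 0.667 | 61.7 | 36.7 |
| winter | 1.00 | 89.5 | 11.3 |
| winter | 1.33 | 99.2 | 1.1 |
| winter | 2.00 | 99.3 | 0.5 |
| winter | 2.50 | 100.6 | 0.3 |
| noon | 0.200 | 5.2 | 95.6 |
| noon | 0.333 | 8.3 | 91.7 |
| noon | 0.417 | 9.6 | 89.3 |
| noon | 0.667 | 17.2 | 83.5 |
| noon | 1.00 | 24.4 | 74.8 |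
| noon | 1.50 | 38.2 | 63.8 |
| noon | 2.50 | 61.6 | 38.7 |

(standard deviation of a reading: 0.5 percentage points)

- at the start none of J is in solution
- L is what J becomes in solution

- how much Z there is at 2.0 min, in percent of the D charged
- concentration of L in solution at 2.0 min, in percent of saturation

1. Read the slopes of Z. Winter gives 0.125 M/min and noon 0.142 M/min. From winter to noon c_D grows 4.14-fold and the rate 1.14-fold, so the passage of J into L looks like the rate-limiting step. Keep the noon value as the feed.
2. Divide the charge by the feed: 2.04 min for this flask. This is the feed time, the time the gas needs to pay for the whole charge of D.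
3. Turn the question round. Suppose c_L stood near saturation: with the feed held, I would look for a feed time ending well before the reading. Assume that entry falls in proportion to the distance from saturation. Past the feed time, c_L then climbs as 1 − exp(−(feed/c_sat) × spare time), where the spare time is the reading time less the feed time. In this flask the feed time is about the time asked, so I expect c_L low.
4. Reckon Z. Winter, near its own feed time of 0.984 min, still read D 11.3% at 1.00 min, a lag of 0.0158 M. Subtracting that lag from what the gas pays in this flask gives my Z of 92.6%.

The forecast says Z 91% (88% to 94%) and c_L 33% of saturation (20% to 50%): “So the reaction is mostly limited by J dissolving, and L stays well below saturation while D is high.” Its Z stands 1.6 percentage points below mine, and on c_L, which step 3 makes low, I part from its figure.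

The flask gives Z 93.4% and c_L 11.3% of saturation, with D 6.36% left, so its Z lies 0.80 points above mine.

    D + L → Z (k = 6.77 /M/s)
    Z → E (k = 4.63 × 10⁻⁵ /s)
    J ⇌ L, rate k3*(csat - [L]) (kL = 0.0222 /s)

Now take the neighbour flask, charged with 0.12 M of D. Its feed time is 0.845 min, which leaves it 1.16 min of spare time, and the climb then gives 77.6% of saturation. At 2.00 min that neighbour flask holds D 0%, Z 99.6% and L 0.0851 M, which is 77.4% of saturation.

The numbers in the tables were generated by integration from invented constants, noise included.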